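The whole route rests on the bond between the tertiary carbinol carbon C7 of the side chain and the vinylic carbon C6. C7, with its methyl group and the two-carbon tether to the trimethylcyclohexene ring, is the carbonyl carbon of dihydro-β-ionone. A ketoreductase turns it into a secondary carbinol, which is inverted to an (S)-triisopropylbenzoate. Its α-lithio derivative adds to an (E)-alkenylboronate that carries the whole right half, with the butenolide ring masked as a silylated (Z)-ene-1,4-diol. Stereospecific 1,2-shift of the alkenyl group from boron to C7 and oxidation of the C–B bond then give, in one operation, the fragment union, the (7S)-alcohol and the (5E)-alkene.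

Key step: step 16

Remark: TBDPS = tert-butyldiphenylsilyl, TES = triethylsilyl. Side-chain atoms C1–C9 are counted from the CH2 on the butenolide. It is assumed that a commercial (R)-selective ketoreductase accepts dihydro-β-ionone. Organometallic intermediates are drawn as covalent monomers; lactols 27 and 37 are anomer mixtures.

Step 1
Reactants: 1 dihydro-β-ionone
Product: 2 (R)-4-(2,6,6-trimethylcyclohex-1-en-1-yl)butan-2-ol
Conditions: (R)-selective ketoreductase (NADPH-dependent alcohol dehydrogenase), NADP+ (cat.), iPrOH, phosphate buffer pH 7, 30 °C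
Reagents that add atoms: none
Why: Enzymatic asymmetric ketone reduction, in which the enzyme pocket should tell methyl from the CH2CH2 chain far better than a small reagent and deliver hydride to one carbonyl face to set the (R)-carbinol.

Step 2
Reactants: 2 (R)-alcohol; 3 2,4,6-triisopropylbenzoic acid
Product: 4 (S)-4-(2,6,6-trimethylcyclohex-1-en-1-yl)butan-2-yl 2,4,6-triisopropylbenzoate
Conditions: PPh3, DIAD, THF, 0 °C → rt
Reagents that add atoms: none
Why: Mitsunobu esterification should proceed by SN2 displacement of the oxyphosphonium group, so the carbinol centre is inverted to (S) and receives the hindered ester that later directs lithiation and serves as leaving group.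

Step 3
Reactants: 5 dibutyl vinylboronate; 6 2,2-dimethylpropane-1,3-diol
Product: 7 5,5-dimethyl-2-vinyl-1,3,2-dioxaborinane
Conditions: pentane, rt; butanol removed under reduced pressure
Reagents that add atoms: none
Why: Transesterification of a boronic ester, driven by the chelating diol and removal of butanol, should give the unhindered six-membered boronate needed later at a congested carbanion.

Step 4
Reactants: 8 propargyl alcohol; 9 allylmagnesium bromide
Product: 11 (Z)-3-iodo-2-(prop-2-en-1-yl)prop-2-en-1-ol, via alkenylmagnesium alkoxide 10 (not isolated)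
Conditions: 9 (2.5 equiv), CuI (10 mol %), Et2O/THF, 0 °C → rt; then I2, −40 → 0 °C
Reagents that add atoms: iodine, II
Why: Copper-catalysed anti-carbomagnesiation of the propargylic alkoxide should place allyl on C2 and magnesium on C3 cis to the CH2O group through the chelate, and iodinolysis with retention fixes the trisubstituted olefin geometry.

Step 5
Reactants: 11 iodo alcohol
Product: 12 (Z)-tert-butyl{[2-(iodomethylidene)pent-4-en-1-yl]oxy}diphenylsilane
Conditions: TBDPSCl, imidazole, CH2Cl2, 0 °C → rt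
Reagents that add atoms: tert-butyl(chloro)diphenylsilane, CC(C)(C)[Si](Cl)(c1ccccc1)c1ccccc1
Why: Standard silylation of a primary alcohol should give an ether that survives acid, base and organolithium steps.

Step 6
Reactants: 12 alkenyl iodide; 13 (tributylstannyl)methanol
Product: 14 (Z)-3-(TBDPS-oxymethyl)hexa-2,5-dien-1-ol
Conditions: 13 (1.5 equiv), Pd(PPh3)4 (5 mol %), 1,4-dioxane, 90 °C
Reagents that add atoms: none
Why: Stille hydroxymethylation, in which oxidative addition to zerovalent palladium and transfer of the CH2OH group from tin should occur with retention of olefin geometry.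

Step 7
Reactants: 14 allylic alcohol
Product: 15 (Z)-tert-butyl{[2-(2-bromoethylidene)pent-4-en-1-yl]oxy}diphenylsilane
Conditions: CBr4, PPh3, CH2Cl2, 0 °C
Reagents that add atoms: tetrabromomethane, BrC(Br)(Br)Br
Why: Appel bromination under neutral conditions should give the primary allylic bromide without transposition, since the SN2′ position is fully substituted.

Step 8
Reactants: 16 2,2-dimethyl-1,3-dioxan-5-one; 17 (S)-1-amino-2-(methoxymethyl)pyrrolidine (SAMP)
Product: 18 SAMP hydrazone of 2,2-dimethyl-1,3-dioxan-5-one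
Conditions: benzene, reflux, water separator
Reagents that add atoms: none
Why: Hydrazone condensation with azeotropic removal of water installs the chiral auxiliary on the protected dihydroxyacetone unit.

Step 9
Reactants: 18 SAMP hydrazone; 15 allylic bromide
Product: 20 SAMP hydrazone of (S)-4-[(2Z)-3-(TBDPS-oxymethyl)hexa-2,5-dien-1-yl]-2,2-dimethyl-1,3-dioxan-5-one, via lithium azaenolate 19 (not isolated)
Conditions: tBuLi (1.05 equiv), THF, −78 °C; then 15, −100 → −78 °C
Reagents that add atoms: none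
Why: SAMP-hydrazone alkylation, in which the chelated lithium azaenolate should be attacked by the allylic bromide on the face opposite the methoxymethylpyrrolidine to set the (S)-centre that becomes C5 of the butenolide (RAMP would give its enantiomer).

Step 10
Reactants: 20 alkylated hydrazone
Product: 22 (3S,5Z)-6-(TBDPS-oxymethyl)-1,3-dihydroxynona-5,8-dien-2-one, via acetonide ketone 21 (not isolated)
Conditions: sat. aq. oxalic acid, Et2O, rt; then 1 M HCl, THF, rt
Reagents that add atoms: water, O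
Why: Mild acidic hydrolysis should cleave first the hydrazone and then the acetonide without enolising the α-centre, while the TBDPS ether survives.

Step 11
Reactants: 22 dihydroxy ketone
Product: 23 (3S,5Z)-1-(TBDPS-oxy)-6-(TBDPS-oxymethyl)-3-hydroxynona-5,8-dien-2-one
Conditions: TBDPSCl (1.05 equiv), imidazole, CH2Cl2, −20 → 0 °C
Reagents that add atoms: tert-butyl(chloro)diphenylsilane, CC(C)(C)[Si](Cl)(c1ccccc1)c1ccccc1
Why: Silylation with a bulky chlorosilane should select the primary over the secondary hydroxyl, leaving the secondary one free to become the lactone oxygen.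

Step 12
Reactants: 23 α-hydroxy ketone; 24 (triphenylphosphoranylidene)ketene
Product: 26 (S)-4-(TBDPS-oxymethyl)-5-[(2Z)-3-(TBDPS-oxymethyl)hexa-2,5-dien-1-yl]furan-2(5H)-one, via acyl ylide 25 (not isolated)
Conditions: 24 (1.2 equiv), toluene, 90 °C
Reagents that add atoms: none
Why: The secondary hydroxyl should add to the ketene ylide and the resulting ester ylide close onto the ketone by intramolecular Wittig olefination, which forms the five-membered butenolide with the ring-enforced cis geometry and leaves the stereocentre untouched.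

Step 13
Reactants: 26 butenolide
Product: 28 (2Z,4S,6Z)-3,7-bis(TBDPS-oxymethyl)deca-2,6,9-triene-1,4-diol, via lactol 27 (not isolated)
Conditions: iBu2AlH (3.5 equiv), CH2Cl2, −78 → 0 °C; aq. Rochelle salt
Reagents that add atoms: none
Why: 1,2-Reduction of the unsaturated lactone by the aluminium hydride should give the (Z)-ene-1,4-diol, a lactone mask with no acidic γ-proton and no electrophilic carbonyl.

Step 14
Reactants: 28 ene-diol
Product: 29 (2Z,4S,6Z)-3,7-bis(TBDPS-oxymethyl)-1,4-bis(TES-oxy)deca-2,6,9-triene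
Conditions: Et3SiCl (2.5 equiv), imidazole, DMAP (cat.), CH2Cl2, 0 °C
Reagents that add atoms: chlorotriethylsilane, CC[Si](Cl)(CC)CC
Why: Silylation gives TES ethers that tolerate organolithium and alkaline peroxide and can later be removed in the presence of TBDPS ethers.

Step 15
Reactants: 29 triene; 7 vinylboronate
Product: 30 2-[(1E,4Z,7S,8Z)-4,8-bis(TBDPS-oxymethyl)-7,10-bis(TES-oxy)deca-1,4,8-trien-1-yl]-5,5-dimethyl-1,3,2-dioxaborinane
Conditions: 7 (4 equiv), second-generation Hoveyda–Grubbs catalyst RuCl2(H2IMes)(=CH-C6H4-2-OiPr) (5 mol %), 1,4-benzoquinone (10 mol %), CH2Cl2, 40 °C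
Reagents that add atoms: none
Why: Olefin cross-metathesis of the only monosubstituted alkene with a vinylboronate should give the (E)-alkenylboronate under thermodynamic control, the trisubstituted olefins being inert.

Step 16
Reactants: 4 (S)-triisopropylbenzoate; 30 alkenylboronate
Product: 34 (3S,4E,7Z,10S,11Z)-7,11-bis(TBDPS-oxymethyl)-3-methyl-10,13-bis(TES-oxy)-1-(2,6,6-trimethylcyclohex-1-en-1-yl)trideca-4,7,11-trien-3-ol, via α-lithiated benzoate 31 (not isolated), via boronate complex 32 (not isolated), via tertiary allylic boronic ester 33 (not isolated)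
Conditions: 4 (1.6 equiv), sBuLi (1.5 equiv), TMEDA, CPME, −60 °C; then 30 (1.0 equiv), −60 → 40 °C; then NaOH (2 M), H2O2 (30%), THF, 0 °C
Reagents that add atoms: hydrogen peroxide, OO
Why: sBuLi/TMEDA should remove the carbinol proton of 4 under direction of the benzoate carbonyl to give the configurationally stable α-oxy organolithium 31 with retention, which adds to boron of 30 with retention to give boronate complex 32. On warming, the alkenyl group migrates from boron to carbon antiperiplanar to the departing triisopropylbenzoate (1,2-metallate rearrangement, inversion at carbon, retention of the (E)-alkene), and oxidation of the C–B bond of 33 with retention installs the hydroxyl. The closest known reaction type is the lithiation–borylation of enantioenriched secondary dialkyl 2,4,6-triisopropylbenzoates with neopentyl glycol boronic esters, followed by oxidation to tertiary alcohols. No ring is closed. The new stereocentre C7 is controlled entirely by the enzyme-set carbinol centre of 4: retention, retention, inversion and retention translate (S)-4 into the (7S)-alcohol. The step needs α-deprotonation in preference to the allylic C–H bonds, which the complex-induced proximity effect of the ester carbonyl secures, and clean boronate formation at a hindered centre, which the unhindered neopentyl glycol ester and the absence of any electrophile other than boron in 30 secure.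

Step 17
Reactants: 34 tertiary alcohol
Product: 35 (3S,4E,7Z,10S,11Z)-7,11-bis(TBDPS-oxymethyl)-3-methyl-1-(2,6,6-trimethylcyclohex-1-en-1-yl)trideca-4,7,11-triene-3,10,13-triol
Conditions: PPTS (0.2 equiv), MeOH/CH2Cl2, 0 °C → rt
Reagents that add atoms: none
Why: Mild acid-catalysed methanolysis should cleave both TES ethers while the bulkier TBDPS ethers and the tertiary allylic alcohol remain.

Step 18
Reactants: 35 triol
Product: 38 (S)-4-(TBDPS-oxymethyl)-5-[(2Z,5E,7S)-3-(TBDPS-oxymethyl)-7-hydroxy-7-methyl-9-(2,6,6-trimethylcyclohex-1-en-1-yl)nona-2,5-dien-1-yl]furan-2(5H)-one, via hydroxy enal 36 (not isolated), via lactol 37 (not isolated)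
Conditions: TEMPO (0.2 equiv), PhI(OAc)2 (2.5 equiv), CH2Cl2, rt
Reagents that add atoms: none
Why: Oxoammonium (TEMPO) oxidation should select the only free primary alcohol; the (Z)-enal closes onto the cis secondary hydroxyl to a lactol, which is oxidised on to the butenolide without touching the secondary or tertiary carbinols.

Step 19
Reactants: 38 bis-silyl ether
Product: 39 target, (S)-5-[(2Z,5E,7S)-7-hydroxy-3-(hydroxymethyl)-7-methyl-9-(2,6,6-trimethylcyclohex-1-en-1-yl)nona-2,5-dien-1-yl]-4-(hydroxymethyl)furan-2(5H)-one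
Conditions: Bu4NF (4 equiv), AcOH (4 equiv), THF, rt
Reagents that add atoms: none
Why: Fluoride-mediated desilylation buffered with acetic acid should free both primary hydroxyls without epimerising the base-sensitive C5 of the butenolide.

Compound list
1 | dihydro-β-ionone, 4-(2,6,6-trimethylcyclohex-1-en-1-yl)butan-2-one | CC(=O)CCC1=C(C)CCCC1(C)C | starting material
2 | (R)-4-(2,6,6-trimethylcyclohex-1-en-1-yl)butan-2-ol | C[C@@H](O)CCC1=C(C)CCCC1(C)C | intermediate
3 | 2,4,6-triisopropylbenzoic acid | CC(C)c1cc(C(C)C)c(C(=O)O)c(C(C)C)c1 | starting material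
4 | (S)-4-(2,6,6-trimethylcyclohex-1-en-1-yl)butan-2-yl 2,4,6-triisopropylbenzoate | C[C@H](OC(=O)c1c(C(C)C)cc(C(C)C)cc1C(C)C)CCC1=C(C)CCCC1(C)C | intermediate
5 | dibutyl vinylboronate | C=CB(OCCCC)OCCCC | starting material
6 | 2,2-dimethylpropane-1,3-diol (neopentyl glycol) | OCC(C)(C)CO | starting material
7 | 5,5-dimethyl-2-vinyl-1,3,2-dioxaborinane | C=CB1OCC(C)(C)CO1 | intermediate
8 | propargyl alcohol | C#CCO | starting material
9 | allylmagnesium bromide | C=CC[Mg]Br | starting material
10 | alkenylmagnesium alkoxide from anti-allylmagnesiation (Mg cis to CH2O) | C=CC/C(CO[Mg]Br)=C/[Mg]Br | intermediate (not isolated)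
11 | (Z)-3-iodo-2-(prop-2-en-1-yl)prop-2-en-1-ol | C=CC/C(CO)=C/I | intermediate
12 | (Z)-tert-butyl{[2-(iodomethylidene)pent-4-en-1-yl]oxy}diphenylsilane | C=CC/C(CO[Si](c1ccccc1)(c1ccccc1)C(C)(C)C)=C/I | intermediate
13 | (tributylstannyl)methanol | CCCC[Sn](CCCC)(CCCC)CO | starting material
14 | (Z)-3-(TBDPS-oxymethyl)hexa-2,5-dien-1-ol | C=CC/C(CO[Si](c1ccccc1)(c1ccccc1)C(C)(C)C)=C/CO | intermediate
15 | (Z)-tert-butyl{[2-(2-bromoethylidene)pent-4-en-1-yl]oxy}diphenylsilane | C=CC/C(CO[Si](c1ccccc1)(c1ccccc1)C(C)(C)C)=C/CBr | intermediate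
16 | 2,2-dimethyl-1,3-dioxan-5-one | CC1(C)OCC(=O)CO1 | starting material
17 | (S)-1-amino-2-(methoxymethyl)pyrrolidine (SAMP) | COC[C@@H]1CCCN1N | starting material
18 | SAMP hydrazone of 2,2-dimethyl-1,3-dioxan-5-one | COC[C@@H]1CCCN1N=C1COC(C)(C)OC1 | intermediate
19 | lithium azaenolate of 18 | COC[C@@H]1CCCN1N([Li])C1=COC(C)(C)OC1 | intermediate (not isolated)
20 | SAMP hydrazone of (S)-4-[(2Z)-3-(TBDPS-oxymethyl)hexa-2,5-dien-1-yl]-2,2-dimethyl-1,3-dioxan-5-one (kinetic C=N isomer drawn) | COC[C@@H]1CCCN1/N=C1/COC(C)(C)O[C@H]1C/C=C(/CC=C)CO[Si](c1ccccc1)(c1ccccc1)C(C)(C)C | intermediate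
21 | (S)-4-[(2Z)-3-(TBDPS-oxymethyl)hexa-2,5-dien-1-yl]-2,2-dimethyl-1,3-dioxan-5-one | O=C1COC(C)(C)O[C@H]1C/C=C(/CC=C)CO[Si](c1ccccc1)(c1ccccc1)C(C)(C)C | intermediate (not isolated)
22 | (3S,5Z)-6-(TBDPS-oxymethyl)-1,3-dihydroxynona-5,8-dien-2-one | OCC(=O)[C@@H](O)C/C=C(/CC=C)CO[Si](c1ccccc1)(c1ccccc1)C(C)(C)C | intermediate
23 | (3S,5Z)-1-(TBDPS-oxy)-6-(TBDPS-oxymethyl)-3-hydroxynona-5,8-dien-2-one | CC(C)(C)[Si](c1ccccc1)(c1ccccc1)OCC(=O)[C@@H](O)C/C=C(/CC=C)CO[Si](c1ccccc1)(c1ccccc1)C(C)(C)C | intermediate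
24 | (triphenylphosphoranylidene)ketene | O=C=C=P(c1ccccc1)(c1ccccc1)c1ccccc1 | starting material
25 | (triphenylphosphoranylidene)acetate ester of 23 (acyl ylide on the secondary oxygen) | CC(C)(C)[Si](c1ccccc1)(c1ccccc1)OCC(=O)[C@H](C/C=C(/CC=C)CO[Si](c1ccccc1)(c1ccccc1)C(C)(C)C)OC(=O)C=P(c1ccccc1)(c1ccccc1)c1ccccc1 | intermediate (not isolated)
26 | (S)-4-(TBDPS-oxymethyl)-5-[(2Z)-3-(TBDPS-oxymethyl)hexa-2,5-dien-1-yl]furan-2(5H)-one | C=CC/C(CO[Si](c1ccccc1)(c1ccccc1)C(C)(C)C)=C/C[C@@H]1OC(=O)C=C1CO[Si](c1ccccc1)(c1ccccc1)C(C)(C)C | intermediate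
27 | lactol of 26, (5S)-2-hydroxy-2,5-dihydrofuran with the same substituents (anomers) | C=CC/C(CO[Si](c1ccccc1)(c1ccccc1)C(C)(C)C)=C/C[C@@H]1OC(O)C=C1CO[Si](c1ccccc1)(c1ccccc1)C(C)(C)C | intermediate (not isolated)
28 | (2Z,4S,6Z)-3,7-bis(TBDPS-oxymethyl)deca-2,6,9-triene-1,4-diol | C=CC/C(CO[Si](c1ccccc1)(c1ccccc1)C(C)(C)C)=C/C[C@H](O)/C(CO[Si](c1ccccc1)(c1ccccc1)C(C)(C)C)=C\CO | intermediate
29 | (2Z,4S,6Z)-3,7-bis(TBDPS-oxymethyl)-1,4-bis(TES-oxy)deca-2,6,9-triene | C=CC/C(CO[Si](c1ccccc1)(c1ccccc1)C(C)(C)C)=C/C[C@H](O[Si](CC)(CC)CC)/C(CO[Si](c1ccccc1)(c1ccccc1)C(C)(C)C)=C\CO[Si](CC)(CC)CC | intermediate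
30 | 2-[(1E,4Z,7S,8Z)-4,8-bis(TBDPS-oxymethyl)-7,10-bis(TES-oxy)deca-1,4,8-trien-1-yl]-5,5-dimethyl-1,3,2-dioxaborinane | CC1(C)COB(/C=C/C/C(CO[Si](c2ccccc2)(c2ccccc2)C(C)(C)C)=C/C[C@H](O[Si](CC)(CC)CC)/C(CO[Si](c2ccccc2)(c2ccccc2)C(C)(C)C)=C\CO[Si](CC)(CC)CC)OC1 | intermediate
31 | (S)-α-lithiated benzoate from 4 (lithium in the place of the carbinol hydrogen) | C[C@]([Li])(OC(=O)c1c(C(C)C)cc(C(C)C)cc1C(C)C)CCC1=C(C)CCCC1(C)C | intermediate (not isolated)
32 | lithium boronate complex of 31 with 30 | [Li+].C[C@](OC(=O)c1c(C(C)C)cc(C(C)C)cc1C(C)C)(CCC1=C(C)CCCC1(C)C)[B-]1(/C=C/C/C(CO[Si](c2ccccc2)(c2ccccc2)C(C)(C)C)=C/C[C@H](O[Si](CC)(CC)CC)/C(CO[Si](c2ccccc2)(c2ccccc2)C(C)(C)C)=C\CO[Si](CC)(CC)CC)OCC(C)(C)CO1 | intermediate (not isolated)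
33 | tertiary allylic neopentyl glycol boronic ester (boron in the place of the later hydroxyl of 34) | C[C@@](B1OCC(C)(C)CO1)(/C=C/C/C(CO[Si](c1ccccc1)(c1ccccc1)C(C)(C)C)=C/C[C@H](O[Si](CC)(CC)CC)/C(CO[Si](c1ccccc1)(c1ccccc1)C(C)(C)C)=C\CO[Si](CC)(CC)CC)CCC1=C(C)CCCC1(C)C | intermediate (not isolated)
34 | (3S,4E,7Z,10S,11Z)-7,11-bis(TBDPS-oxymethyl)-3-methyl-10,13-bis(TES-oxy)-1-(2,6,6-trimethylcyclohex-1-en-1-yl)trideca-4,7,11-trien-3-ol | C[C@@](O)(/C=C/C/C(CO[Si](c1ccccc1)(c1ccccc1)C(C)(C)C)=C/C[C@H](O[Si](CC)(CC)CC)/C(CO[Si](c1ccccc1)(c1ccccc1)C(C)(C)C)=C\CO[Si](CC)(CC)CC)CCC1=C(C)CCCC1(C)C | intermediate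
35 | (3S,4E,7Z,10S,11Z)-7,11-bis(TBDPS-oxymethyl)-3-methyl-1-(2,6,6-trimethylcyclohex-1-en-1-yl)trideca-4,7,11-triene-3,10,13-triol | C[C@@](O)(/C=C/C/C(CO[Si](c1ccccc1)(c1ccccc1)C(C)(C)C)=C/C[C@H](O)/C(CO[Si](c1ccccc1)(c1ccccc1)C(C)(C)C)=C\CO)CCC1=C(C)CCCC1(C)C | intermediate
36 | (Z)-hydroxy enal from oxidation of the primary alcohol of 35 | C[C@@](O)(/C=C/C/C(CO[Si](c1ccccc1)(c1ccccc1)C(C)(C)C)=C/C[C@H](O)/C(CO[Si](c1ccccc1)(c1ccccc1)C(C)(C)C)=C\C=O)CCC1=C(C)CCCC1(C)C | intermediate (not isolated)
37 | lactol from ring closure of 36 (anomers) | C[C@@](O)(/C=C/C/C(CO[Si](c1ccccc1)(c1ccccc1)C(C)(C)C)=C/C[C@@H]1OC(O)C=C1CO[Si](c1ccccc1)(c1ccccc1)C(C)(C)C)CCC1=C(C)CCCC1(C)C | intermediate (not isolated)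
38 | (S)-4-(TBDPS-oxymethyl)-5-[(2Z,5E,7S)-3-(TBDPS-oxymethyl)-7-hydroxy-7-methyl-9-(2,6,6-trimethylcyclohex-1-en-1-yl)nona-2,5-dien-1-yl]furan-2(5H)-one | C[C@@](O)(/C=C/C/C(CO[Si](c1ccccc1)(c1ccccc1)C(C)(C)C)=C/C[C@@H]1OC(=O)C=C1CO[Si](c1ccccc1)(c1ccccc1)C(C)(C)C)CCC1=C(C)CCCC1(C)C | intermediate
39 | (S)-5-[(2Z,5E,7S)-7-hydroxy-3-(hydroxymethyl)-7-methyl-9-(2,6,6-trimethylcyclohex-1-en-1-yl)nona-2,5-dien-1-yl]-4-(hydroxymethyl)furan-2(5H)-one | CC1=C(CC[C@](C)(O)/C=C/C/C(=C/C[C@@H]2OC(=O)C=C2CO)CO)C(C)(C)CCC1 | target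

Total step count: 19. Longest linear sequence: 15 steps (steps 4–7 and 9–19, from propargyl alcohol).

Steps most likely to fail

Step 16. Metalation of 4 may be incomplete, capture of the hindered carbanion by the large boronate 30 may be slow or reversible, or proton transfer from the doubly allylic CH2 of 30 may compete. The fallback keeps the stereospecific boron chemistry but runs it on a small partner and joins the fragments by metathesis. It sets out from 4: lithiated 31 is trapped with an excess of vinylboronate 7 to give boronate complex F1, which rearranges on warming to the tertiary allylic boronic ester F2 and is oxidised with NaOH/H2O2 to the (S)-vinyl carbinol F3. Cross-metathesis of F3 with the terminal olefin of 29 (second-generation Hoveyda–Grubbs catalyst) then forms the (E)-alkene and comes back to the route at 34.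

Step 18. The oxidation may stall at the lactol, may also attack the secondary allylic hydroxyl, or the lactol may dehydrate to a furan under the acetic acid that is released. The fallback goes through the carboxylic acid instead of the lactol. It sets out from 35: a primary-selective aerobic oxidation (Cu(MeCN)4OTf, 2,2′-bipyridine, TEMPO, N-methylimidazole, air) is stopped at hydroxy enal 36, and chlorite oxidation (NaClO2, NaH2PO4, 2-methyl-2-butene) gives the (Z)-hydroxy acid F4. F4 lactonises on mild acidification and comes back to the route at 38.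

Step 15. Ruthenium hydride species may move the terminal double bond of the skipped diene into conjugation, and self-metathesis of either partner may consume material. The fallback forms the C–B bond by C–H borylation instead of metathesis. It sets out from 29: a palladium-catalysed boryl-Heck reaction with 2-chloro-1,3,2-benzodioxaborole (Pd2(dba)3, a bulky phosphine, a hindered amine base) gives the (E)-alkenyl catechol boronate F5. Transesterification of F5 with neopentyl glycol 6 comes back to the route at 30.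

Further compounds
F1 | step 16 | lithium boronate complex of 31 with vinylboronate 7 | [Li+].C[C@](OC(=O)c1c(C(C)C)cc(C(C)C)cc1C(C)C)(CCC1=C(C)CCCC1(C)C)[B-]1(C=C)OCC(C)(C)CO1
F2 | step 16 | 5,5-dimethyl-2-[(R)-3-methyl-5-(2,6,6-trimethylcyclohex-1-en-1-yl)pent-1-en-3-yl]-1,3,2-dioxaborinane | C[C@@](B1OCC(C)(C)CO1)(C=C)CCC1=C(C)CCCC1(C)C
F3 | step 16 | (S)-3-methyl-5-(2,6,6-trimethylcyclohex-1-en-1-yl)pent-1-en-3-ol | C[C@@](O)(C=C)CCC1=C(C)CCCC1(C)C
F4 | step 18 | (2Z,4S,6Z,9E,11S)-3,7-bis(TBDPS-oxymethyl)-4,11-dihydroxy-11-methyl-13-(2,6,6-trimethylcyclohex-1-en-1-yl)trideca-2,6,9-trienoic acid | C[C@@](O)(/C=C/C/C(CO[Si](c1ccccc1)(c1ccccc1)C(C)(C)C)=C/C[C@H](O)/C(CO[Si](c1ccccc1)(c1ccccc1)C(C)(C)C)=C\C(=O)O)CCC1=C(C)CCCC1(C)C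
F5 | step 15 | 2-[(1E,4Z,7S,8Z)-4,8-bis(TBDPS-oxymethyl)-7,10-bis(TES-oxy)deca-1,4,8-trien-1-yl]-1,3,2-benzodioxaborole | B1(/C=C/C/C(CO[Si](c2ccccc2)(c2ccccc2)C(C)(C)C)=C/C[C@H](O[Si](CC)(CC)CC)/C(CO[Si](c2ccccc2)(c2ccccc2)C(C)(C)C)=C\CO[Si](CC)(CC)CC)Oc2ccccc2O1
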